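The numbers are invented; the run is a simulation.

Watch the first nucleophile.

| flask | starting material | first nucleophile | second nucleophile | temperature | time |
|---|---|---|---|---|---|
| north-west | 0.30 M | 0.500 equiv | 1.05 equiv | 105 °C | 20 h |
| south-east | 0.30 M | 0.500 equiv | 1.05 equiv | 120 °C | 20 h |
| south | 0.30 M | 0.500 equiv | 1.05 equiv | 135 °C | 20 h |
| west | 0.30 M | 0.500 equiv | 1.05 equiv | 90 °C | 20 h |

* the flask that comes out highest in amount of target, in percent of the starting material charged, or "all alike" when all lie within 1.5 percentage points (north-west / south-east / south / west / all alike)
* target at the end, in percent of the starting material charged, north-west
* target at the end, in percent of the starting material charged, south-east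
* target at the end, in percent of the starting material charged, south
* target at the end, in percent of the starting material charged, west

- the constants hold at 90 °C; other temperatures follow from the activation energies and enthalpies

    starting material ⇌ intermediate (K1 = 0.14, k1 = 0.322 /h, Ea1 = 112 kJ/mol, ΔH1 = −5.00 kJ/mol)
    first nucleophile + intermediate → target (k2 = 1640 /M/h, Ea2 = 76.0 kJ/mol)
    second nucleophile + intermediate → other capture product (k3 = 326 /M/h, Ea3 = 55.0 kJ/mol)
    second nucleophile → decomposition product (k4 = 1.05 × 10⁻⁴ /h, Ea4 = 129 kJ/mol)
    second nucleophile ⇌ dormant form (K5 = 1.58, k5 = 2.28 /h, Ea5 = 100 kJ/mol, ΔH5 = −28.0 kJ/mol)
    (constants at 90 °C)

The starting material opens reversibly to an intermediate, which the first nucleophile captures to give the target and the second nucleophile captures to give the other capture product; the second nucleophile also exchanges with a dormant form. The first nucleophile is charged at 0.500 equiv and each target takes one of it, so in these flasks it is the limiting reagent for that product, and I ask whether that ceiling is reached.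

I begin by counting half-lives of opening: in west, at 90 °C, one half-life is 2.15 h, so 20 h holds 9.29 of them and leaves 0.160% unopened by this count. My objection is that the intermediate can fall back, but at the start of west it falls back at 2.30 /h, far more slowly than the first nucleophile takes it at 246 /h, so at that moment I treat opening as the rate-limiting step.

The harder objection is the competitor, because the capture constants differ by a factor of just 5.03 while the second nucleophile is charged at twice the first. Its exchange with the dormant form, however, relaxes with a half-life of 0.186 h in west, which is shorter than the half-life of opening, so I take the free part as a steady fraction of the pool of free and dormant second nucleophile together.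

I therefore carry one quantity, σ, the ratio of the two capture constants multiplied by one plus the dormancy equilibrium constant, which is the selectivity factor of the first nucleophile against that whole pool; it is 13.0 in west. Both nucleophiles draw on the same intermediate, so, with decomposition set aside, I reckon the fraction of first nucleophile left as the fraction of the pool left, raised to the power σ. Suppose the starting material ends up captured and the first nucleophile takes nearly its full charge; then the pool in west ends at a fraction 0.524, which by this estimate leaves 0.0227% of the first nucleophile's charge and puts the target at 50.0%.

Heat might spoil this, but the drift of the opening equilibrium from 0.14 to 0.117 in south gives me the temperature scale, and with it σ in south comes out at 17.0, larger than in west, so I expect south at the ceiling as well.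

The forecast gives 49.9% for north-west, 49.9% for south-east, 50% for south and 49.9% for west, and its verdict is all alike, on the ground that “temperature changes the speed but not the outcome”.

The simulation gives 50.0% for north-west, 50.0% for south-east, 50.0% for south and 50.0% for west, so the verdict is all alike.

The wearing away of the first nucleophile is the main reason for this ceiling: with it held level, the target in west rises from 50.0% to 85.6%. In west, free second nucleophile at 20% of its charge at the end gives through σ 0.0235% of the first nucleophile's charge left, against a reading of 0.025%. In the neighbour of west charged with 2.00 equiv of first nucleophile, free second nucleophile ends at 37%, so σ gives 49.3% of first nucleophile left, against a reading of 53%, with the target at 94.3%.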